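**Retrosynthetic overview**

Numbering of the target (bicyclo[3.2.1]octane): C1 H-bridgehead, C2 ketone, C3 C–OMe, C4 =CH, C5 allyl bridgehead, C6 CHMe, C7 CHAr, C8 bridging ketone.
Key disconnection: C4–C5 and C1–C8, both in the six-membered ring C1–C2–C3–C4–C5–C8. This is a formal [4+2] between a tethered allyl(alkyl)ketene (C5=C8=O) and a 1,2-dimethoxy-3-silyloxydiene (C4=C3–C2=C1) within acyclic acid chloride 19. The five-membered ring (C1–C8) closes first, then the six-membered ring (C4–C5), which also completes the seven-membered ring.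
Enabling feature: that ring is a cyclohex-4-ene-1,3-dione in which C8/C5 have the polarity of a ketene (acyl carbon, then enolate carbon) and C1/C4 that of the two ends of a 1-alkoxy-3-silyloxydiene (nucleophilic CH, then electrophilic CH–OMe). C1 is a bridgehead, so the β-diketone cannot enolise once it is formed.
Precursor: C6/C7 come from an enamine-catalysed Michael addition of propanal to the nitrostyrene. The nitro group then activates C1 for acylation by the C2–C4 unit and is removed. The C5 allyl group and C8 come from a Wittig/Claisen homologation of the aldehyde.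

Key step: step 11

Assumption: compounds 1 and 10 are taken as commercial; the Z geometry written for the 2,3-dimethoxyacryloyl unit is the expected major isomer and is not critical, because that CH(OMe)= carbon loses its methoxy group in step 11.

Step 1
Reactants: 1 allyl chloromethyl ether; 2 triphenylphosphine
Product: 3 (allyloxymethyl)triphenylphosphonium chloride
Conditions: toluene, 60 °C; filter, dry
Reagents that add atoms: none
Why: SN2 quaternisation of the phosphine by the reactive α-chloro ether gives the alkoxymethylphosphonium salt needed for the one-carbon homologating Wittig reaction of step 5.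

Step 2
Reactants: 4 methyl methoxyacetate; 5 methyl formate
Product: 7 methyl (Z)-2,3-dimethoxyacrylate, via sodium formyl enolate 6 (not isolated)
Conditions: NaH, THF, 0 °C → rt; then Me2SO4, DMF, rt
Reagents that add atoms: dimethyl sulfate, COS(=O)(=O)OC
Why: Crossed Claisen formylation of the ester enolate followed by O-methylation of the formyl enolate with a hard electrophile is the standard β-methoxyacrylate synthesis and should give mainly the isomer with the two methoxy groups cis (Z).

Step 3
Reactants: 7 methyl (Z)-2,3-dimethoxyacrylate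
Product: 8 (Z)-2,3-dimethoxyacrylic acid
Conditions: LiOH, THF/H2O, 0 °C → rt; then 1 M HCl to pH 3, 0 °C
Reagents that add atoms: lithium hydroxide, [Li+].[OH-]
Why: Ester saponification by acyl–oxygen cleavage; the push–pull enol ether is inert to cold hydroxide and should survive brief cold acidification.

Step 4
Reactants: 9 propanal; 10 (E)-1,2-dimethoxy-4-(2-nitrovinyl)benzene
Product: 11 (2R,3S)-3-(3,4-dimethoxyphenyl)-2-methyl-4-nitrobutanal
Conditions: 9 (3 equiv), (S)-2-[diphenyl(trimethylsilyloxy)methyl]pyrrolidine (10 mol%), 4-nitrophenol (10 mol%), toluene, 0 °C → rt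
Reagents that add atoms: none
Why: Enamine-catalysed asymmetric Michael addition of an aldehyde to a nitroalkene, in which the bulky diphenyl(silyloxy)methyl group of the (S)-catalyst shields one face of the E-enamine and the acyclic synclinal transition state should give the syn (2R,3S) adduct, fixing C6 and C7 of the target (methyl and aryl trans on the later five-membered ring).

Step 5
Reactants: 11 (2R,3S)-3-(3,4-dimethoxyphenyl)-2-methyl-4-nitrobutanal; 3 (allyloxymethyl)triphenylphosphonium chloride
Product: 13 4-[(2S,3R)-3-methyl-1-nitro-5-(prop-2-en-1-yloxy)pent-4-en-2-yl]-1,2-dimethoxybenzene (E/Z mixture), via phosphorus ylide 12 (not isolated)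
Conditions: 3 (2.5 equiv), KN(SiMe3)2 (2.4 equiv), THF, −78 °C; then 11, −78 → 0 °C; aq NH4Cl
Reagents that add atoms: none
Why: Wittig olefination with an alkoxymethylene ylide extends the chain by one carbon (the future C8) and installs the allyl vinyl ether; the excess ylide absorbs the acidic nitromethylene proton (the nitronate is reprotonated on work-up) and the low temperature should protect the α-stereocentre.

Step 6
Reactants: 13 4-[(2S,3R)-3-methyl-1-nitro-5-(prop-2-en-1-yloxy)pent-4-en-2-yl]-1,2-dimethoxybenzene; 8 (Z)-2,3-dimethoxyacrylic acid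
Product: 15 (1Z,5S,6R)-5-(3,4-dimethoxyphenyl)-1,2-dimethoxy-6-methyl-4-nitro-8-(prop-2-en-1-yloxy)octa-1,7-dien-3-one (C4 epimers), via acylimidazole 14 (not isolated)
Conditions: 8, 1,1′-carbonyldiimidazole, THF, rt; separately 13, KOtBu (1.0 equiv), THF/DMSO, 0 °C; combine, rt; AcOH
Reagents that add atoms: none
Why: C-Acylation of a primary nitronate by an acylimidazole forms the C1–C2 bond, with the nitro group as a traceless activating group and the released imidazolide deprotonating the more acidic α-nitro ketone; exactly one equivalent of alkoxide is used so that no free KOtBu remains to isomerise the allyl ether, and the new stereocentre is erased in step 7.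

Step 7
Reactants: 15 (1Z,5S,6R)-5-(3,4-dimethoxyphenyl)-1,2-dimethoxy-6-methyl-4-nitro-8-(prop-2-en-1-yloxy)octa-1,7-dien-3-one
Product: 16 (1Z,5S,6R)-5-(3,4-dimethoxyphenyl)-1,2-dimethoxy-6-methyl-8-(prop-2-en-1-yloxy)octa-1,7-dien-3-one
Conditions: Bu3SnH (1.5 equiv), AIBN (cat.), toluene, 80 °C
Reagents that add atoms: none
Why: Radical denitration of a secondary α-nitro ketone (stannyl radical adds to the nitro group, C–N homolysis gives the ketone-stabilised radical, hydrogen-atom transfer from Bu3SnH) removes the activating group without touching the enol ethers or the stereocentres.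

Step 8
Reactants: 16 (1Z,5S,6R)-5-(3,4-dimethoxyphenyl)-1,2-dimethoxy-6-methyl-8-(prop-2-en-1-yloxy)octa-1,7-dien-3-one
Product: 17 (3R,4S,7Z)-4-(3,4-dimethoxyphenyl)-7,8-dimethoxy-3-methyl-6-oxo-2-(prop-2-en-1-yl)oct-7-enal (C2 epimers)
Conditions: o-xylene, 2,6-di-tert-butyl-4-methylphenol (cat.), 160 °C, sealed tube
Reagents that add atoms: none
Why: Thermal Claisen rearrangement ([3,3]-sigmatropic shift through a chair transition state) moves the allyl group from oxygen to C5 and releases the C8 aldehyde; the C5 configuration is immaterial because C5 becomes the sp2 ketene carbon in step 11.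

Step 9
Reactants: 17 (3R,4S,7Z)-4-(3,4-dimethoxyphenyl)-7,8-dimethoxy-3-methyl-6-oxo-2-(prop-2-en-1-yl)oct-7-enal
Product: 18 (3R,4S,7Z)-4-(3,4-dimethoxyphenyl)-7,8-dimethoxy-3-methyl-6-oxo-2-(prop-2-en-1-yl)oct-7-enoic acid (C2 epimers)
Conditions: NaClO2, NaH2PO4, 2-methyl-2-butene, tBuOH/H2O, 0 °C → rt
Reagents that add atoms: sodium chlorite, [Na+].[O-]Cl=O
Why: Pinnick oxidation of the aldehyde to the acid under buffered conditions with 2-methyl-2-butene as HOCl scavenger, which should spare the alkene, the electron-rich arene and the β-methoxy enone.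

Step 10
Reactants: 18 (3R,4S,7Z)-4-(3,4-dimethoxyphenyl)-7,8-dimethoxy-3-methyl-6-oxo-2-(prop-2-en-1-yl)oct-7-enoic acid
Product: 19 (3R,4S,7Z)-4-(3,4-dimethoxyphenyl)-7,8-dimethoxy-3-methyl-6-oxo-2-(prop-2-en-1-yl)oct-7-enoyl chloride (C2 epimers)
Conditions: 1-chloro-N,N,2-trimethylprop-1-en-1-amine (1.2 equiv), CH2Cl2, 0 °C → rt; evaporate, use crude
Reagents that add atoms: 1-chloro-N,N,2-trimethylprop-1-en-1-amine, CC(C)=C(Cl)N(C)C
Why: The α-chloroenamine converts the acid into the acid chloride under neutral conditions, without HCl or iminium chloride species that the acid-labile β-methoxy enone would not tolerate.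

Step 11
Reactants: 19 (3R,4S,7Z)-4-(3,4-dimethoxyphenyl)-7,8-dimethoxy-3-methyl-6-oxo-2-(prop-2-en-1-yl)oct-7-enoyl chloride
Product: 23 kadsurenin D, via keto ketene 20 (not isolated), via silyl dienol ether ketene 21 (not isolated), via bicyclic silyl enol ether 22 (not isolated)
Conditions: Et3N (2.1 equiv), CH2Cl2 (0.01 M), rt → 40 °C; then −78 °C, tBuMe2SiOTf (1.2 equiv), → rt; then 1 M HCl, THF, 0 °C
Reagents that add atoms: none
Why: Proposed new method: Et3N dehydrochlorinates the α-branched acid chloride to allyl(alkyl)ketene 20 before tBuMe2SiOTf/Et3N turns the β-methoxy enone into the 1,2-dimethoxy-3-silyloxydiene 21; its terminal carbon C1 then adds in the ketene plane to C8 (5-endo-dig closure of the cyclopentane) with transfer of the silyl group to the new enolate oxygen, and the resulting C5 silyl enol ether closes the six-membered ring (and with it the seven-membered ring) by a silyl triflate-catalysed Mukaiyama–Michael addition to C4 of the β-methoxy enone (6-endo-trig), acid work-up expelling methanol and the silyl group to give the C3=C4 enone. The closest known reaction types are the tBuMe2SiOTf/Et3N-mediated intramolecular double Michael (formal Diels–Alder) reaction of 2-silyloxydienes with tethered acrylates, the stepwise cyclocondensation of 1-methoxy-3-silyloxydienes, and the carbocyclisation of ketenes by tethered π-nucleophiles; a ketene as the two-carbon partner of such a diene in a bridging mode is new. C1 is set in the first closure: the ketene arm on C6 can reach only the diene face on which C6 stands out of plane, and A(1,3) strain in the Z silyl enol ether puts the C7 hydrogen in plane and the aryl group on the other face, so the dienyl chain should end trans to aryl on the cyclopentane. C5 is then set by the bridge itself, which can only span the ring cis, so the allyl group ends exo, while C6 and C7 are carried over from step 4. The step needs C–C rather than O–C closure and ring closure before loss of the C1 proton (a C1 enol would be planar and could never become the bridgehead); the silyl shift blocks the enolate oxygen, C1 has only one carbonyl neighbour until the bicycle exists, the near-stoichiometric amine leaves no free base, and forming the ketene before the diene excludes direct acylation, which would give no C5 nucleophile.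

**Compound list**

1 | allyl chloromethyl ether | C=CCOCCl | starting material
2 | triphenylphosphine | c1ccc(cc1)P(c1ccccc1)c1ccccc1 | starting material
3 | (allyloxymethyl)triphenylphosphonium chloride | C=CCOC[P+](c1ccccc1)(c1ccccc1)c1ccccc1.[Cl-] | intermediate
4 | methyl methoxyacetate | COCC(=O)OC | starting material
5 | methyl formate | COC=O | starting material
6 | sodium 2,3-dimethoxy-3-oxoprop-1-en-1-olate (formed in the flask) | [Na+].[O-]C=C(OC)C(=O)OC | intermediate
7 | methyl (Z)-2,3-dimethoxyacrylate | CO/C=C(\OC)C(=O)OC | intermediate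
8 | (Z)-2,3-dimethoxyacrylic acid | CO/C=C(\OC)C(=O)O | intermediate
9 | propanal | CCC=O | starting material
10 | (E)-1,2-dimethoxy-4-(2-nitrovinyl)benzene | COc1ccc(/C=C/[N+](=O)[O-])cc1OC | starting material
11 | (2R,3S)-3-(3,4-dimethoxyphenyl)-2-methyl-4-nitrobutanal | [O-][N+](=O)C[C@H](c1ccc(OC)c(OC)c1)[C@@H](C)C=O | intermediate
12 | (allyloxymethylene)triphenylphosphorane (formed in the flask) | C=CCOC=P(c1ccccc1)(c1ccccc1)c1ccccc1 | intermediate
13 | 4-[(2S,3R)-3-methyl-1-nitro-5-(prop-2-en-1-yloxy)pent-4-en-2-yl]-1,2-dimethoxybenzene, E/Z mixture at the enol ether | [O-][N+](=O)C[C@H](c1ccc(OC)c(OC)c1)[C@@H](C)C=COCC=C | intermediate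
14 | (Z)-1-(1H-imidazol-1-yl)-2,3-dimethoxyprop-2-en-1-one (formed in the flask) | CO/C=C(\OC)C(=O)n1ccnc1 | intermediate
15 | (1Z,5S,6R)-5-(3,4-dimethoxyphenyl)-1,2-dimethoxy-6-methyl-4-nitro-8-(prop-2-en-1-yloxy)octa-1,7-dien-3-one, both C4 epimers, 7E/7Z | CO/C=C(\OC)C(=O)C([N+](=O)[O-])[C@H](c1ccc(OC)c(OC)c1)[C@@H](C)C=COCC=C | intermediate
16 | (1Z,5S,6R)-5-(3,4-dimethoxyphenyl)-1,2-dimethoxy-6-methyl-8-(prop-2-en-1-yloxy)octa-1,7-dien-3-one, 7E/7Z | CO/C=C(\OC)C(=O)C[C@H](c1ccc(OC)c(OC)c1)[C@@H](C)C=COCC=C | intermediate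
17 | (3R,4S,7Z)-4-(3,4-dimethoxyphenyl)-7,8-dimethoxy-3-methyl-6-oxo-2-(prop-2-en-1-yl)oct-7-enal, both C2 epimers | CO/C=C(\OC)C(=O)C[C@H](c1ccc(OC)c(OC)c1)[C@@H](C)C(CC=C)C=O | intermediate
18 | (3R,4S,7Z)-4-(3,4-dimethoxyphenyl)-7,8-dimethoxy-3-methyl-6-oxo-2-(prop-2-en-1-yl)oct-7-enoic acid, both C2 epimers | CO/C=C(\OC)C(=O)C[C@H](c1ccc(OC)c(OC)c1)[C@@H](C)C(CC=C)C(=O)O | intermediate
19 | (3R,4S,7Z)-4-(3,4-dimethoxyphenyl)-7,8-dimethoxy-3-methyl-6-oxo-2-(prop-2-en-1-yl)oct-7-enoyl chloride, both C2 epimers | CO/C=C(\OC)C(=O)C[C@H](c1ccc(OC)c(OC)c1)[C@@H](C)C(CC=C)C(Cl)=O | intermediate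
20 | (3R,4S,7Z)-4-(3,4-dimethoxyphenyl)-7,8-dimethoxy-3-methyl-2-(prop-2-en-1-yl)octa-1,7-diene-1,6-dione (keto ketene, formed in the flask) | CO/C=C(\OC)C(=O)C[C@H](c1ccc(OC)c(OC)c1)[C@@H](C)C(CC=C)=C=O | intermediate
21 | (3R,4R,5Z,7Z)-6-[(tert-butyldimethylsilyl)oxy]-4-(3,4-dimethoxyphenyl)-7,8-dimethoxy-3-methyl-2-(prop-2-en-1-yl)octa-1,5,7-trien-1-one (silyl dienol ether ketene, formed in the flask; 5Z expected) | CO/C=C(\OC)/C(O[Si](C)(C)C(C)(C)C)=C/[C@H](c1ccc(OC)c(OC)c1)[C@@H](C)C(CC=C)=C=O | intermediate
22 | 5-allyl-2-[(tert-butyldimethylsilyl)oxy]-7-(3,4-dimethoxyphenyl)-3,4-dimethoxy-6-methylbicyclo[3.2.1]oct-2-en-8-one, C1/C5/C6/C7 configured as in 23, both C4 epimers (formed in the flask) | C=CC[C@]12C(OC)C(OC)=C(O[Si](C)(C)C(C)(C)C)[C@H](C1=O)[C@H](c1ccc(OC)c(OC)c1)[C@H]2C | intermediate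
23 | kadsurenin D, (1S,5S,6R,7R)-7-(3,4-dimethoxyphenyl)-3-methoxy-6-methyl-5-(prop-2-en-1-yl)bicyclo[3.2.1]oct-3-ene-2,8-dione | C=CC[C@]12C=C(OC)C(=O)[C@H](C1=O)[C@H](c1ccc(OC)c(OC)c1)[C@H]2C | target

**Step count and risks**

Total step count: 11. Longest linear sequence: 8 steps (steps 4 to 11; the branch through steps 2, 3 and 6 to 11 is equally long).

Steps most likely to fail:

1. Step 11 (proposed new method). The cascade may stop after the first bond, by loss of the C1 proton to a planar 2-acylcyclopentanone enol that cannot close the bridge. It may also close through the enolate oxygen instead of C5, or the ketene may dimerise before the diene is formed.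

2. Step 6. The nitronate may react through oxygen, or add to the β-carbon of the β-methoxyacryloyl imidazolide with loss of methoxide, instead of C-acylation. The fallback makes the C1–C2 bond at the aldehyde level, where nitronates react at carbon, and completes the enone unit afterwards. It sets out from 13. Henry reaction with methoxyacetaldehyde (Bu4NF cat., THF, 0 °C) should give (4S,5R)-4-(3,4-dimethoxyphenyl)-1-methoxy-5-methyl-3-nitro-7-(prop-2-en-1-yloxy)hept-6-en-2-ol F1. Dess–Martin oxidation gives the α-nitro ketone (4S,5R)-4-(3,4-dimethoxyphenyl)-1-methoxy-5-methyl-3-nitro-7-(prop-2-en-1-yloxy)hept-6-en-2-one F2, and Bu3SnH/AIBN gives (4S,5R)-4-(3,4-dimethoxyphenyl)-1-methoxy-5-methyl-7-(prop-2-en-1-yloxy)hept-6-en-2-one F3. Condensation with Me2NCH(OMe)2 (90 °C) at the more acidic, less hindered methoxymethylene carbon gives the enaminone (5S,6R)-1-(dimethylamino)-5-(3,4-dimethoxyphenyl)-2-methoxy-6-methyl-8-(prop-2-en-1-yloxy)octa-1,7-dien-3-one F4. Aqueous NaOH/THF hydrolyses it to sodium (5S,6R)-5-(3,4-dimethoxyphenyl)-2-methoxy-6-methyl-3-oxo-8-(prop-2-en-1-yloxy)octa-1,7-dien-1-olate F5, and O-methylation with Me2SO4 returns the route at 16.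

3. Step 8. The keto aldehyde may not survive the temperature of the rearrangement (intramolecular aldol or ene reactions, polymerisation of the enol ether). The fallback brings in the allyl group catalytically at room temperature. It sets out from 16. Selective hydrolysis of the simple enol ether (pyridinium p-toluenesulfonate, wet THF; the push–pull β-methoxy enone should hydrolyse far more slowly) gives (3S,4S,7Z)-4-(3,4-dimethoxyphenyl)-7,8-dimethoxy-3-methyl-6-oxooct-7-enal F6. Direct α-allylation under combined enamine and zerovalent palladium catalysis (Pd(PPh3)4, pyrrolidine, allyl acetate, DMSO, rt; a Tsuji–Trost reaction on the enamine) returns the route at 17.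

**Further compounds**

F1 | step 6 | (4S,5R)-4-(3,4-dimethoxyphenyl)-1-methoxy-5-methyl-3-nitro-7-(prop-2-en-1-yloxy)hept-6-en-2-ol (C2/C3 epimers) | COCC(O)C([N+](=O)[O-])[C@H](c1ccc(OC)c(OC)c1)[C@@H](C)C=COCC=C
F2 | step 6 | (4S,5R)-4-(3,4-dimethoxyphenyl)-1-methoxy-5-methyl-3-nitro-7-(prop-2-en-1-yloxy)hept-6-en-2-one (C3 epimers) | COCC(=O)C([N+](=O)[O-])[C@H](c1ccc(OC)c(OC)c1)[C@@H](C)C=COCC=C
F3 | step 6 | (4S,5R)-4-(3,4-dimethoxyphenyl)-1-methoxy-5-methyl-7-(prop-2-en-1-yloxy)hept-6-en-2-one | COCC(=O)C[C@H](c1ccc(OC)c(OC)c1)[C@@H](C)C=COCC=C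
F4 | step 6 | (5S,6R)-1-(dimethylamino)-5-(3,4-dimethoxyphenyl)-2-methoxy-6-methyl-8-(prop-2-en-1-yloxy)octa-1,7-dien-3-one | CN(C)C=C(OC)C(=O)C[C@H](c1ccc(OC)c(OC)c1)[C@@H](C)C=COCC=C
F5 | step 6 | sodium (5S,6R)-5-(3,4-dimethoxyphenyl)-2-methoxy-6-methyl-3-oxo-8-(prop-2-en-1-yloxy)octa-1,7-dien-1-olate | [Na+].[O-]C=C(OC)C(=O)C[C@H](c1ccc(OC)c(OC)c1)[C@@H](C)C=COCC=C
F6 | step 8 | (3S,4S,7Z)-4-(3,4-dimethoxyphenyl)-7,8-dimethoxy-3-methyl-6-oxooct-7-enal | CO/C=C(\OC)C(=O)C[C@H](c1ccc(OC)c(OC)c1)[C@@H](C)CC=O
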